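Bet against piling on partner: judge the delta run by how long target survives, not by how fast it forms.

| setting | theta | beta | epsilon | delta |
|---|---|---|---|---|
| starting material | 0.120 M | 0.120 M | 0.240 M | 0.120 M |
| partner | 0.240 M | 0.720 M | 0.240 M | 1.70 M |
| time |  |  |  | 68 min |

| run | time / min | [target] / M |
|---|---|---|
| theta run | 2.7 | 4 × 10⁻⁴ |
| theta run | 5.2 | 0.0035 |
| theta run | 9.9 | 0.0059 |
| theta run | 19 | 0.0175 |
| theta run | 36 | 0.0332 |
| theta run | 68 | 0.0541 |
| beta run | 2.7 | 0.0032 |
| beta run | 5.2 | 0.0050 |
| beta run | 9.9 | 0.0109 |
| beta run | 19 | 0.0191 |
| beta run | 36 | 0.0298 |
| beta run | 68 | 0.0395 |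
| epsilon run | 2.7 | 0.0016 |
| epsilon run | 5.2 | 0.0043 |
| epsilon run | 9.9 | 0.0114 |
| epsilon run | 19 | 0.0224 |
| epsilon run | 36 | 0.0484 |
| epsilon run | 68 | 0.0811 |

(each reading ± 0.001 M)

1. order of the initial rate in [partner], near the charge of the theta run, the rate being that where two percent of its starting material are target
2. order of the initial rate in [starting material], near the charge of the theta run, the rate being that where two percent of its starting material are target (one fixed amount of target, the same in the runs compared)
3. target in the delta run at 68 min, as a share of the starting material charged

- Overall: starting material + partner -> target.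
- Constant volume, constant temperature.
- Readings of a species count what is bound in complexes too.
- "The second partner" is partner.
- An order is taken over about fifteen percent of the charge, up and down.

Start with the beta run. Up to 9.9 min it makes target at about 0.00110 M min⁻¹, but between 36 min and 68 min it climbs at 3.03 × 10⁻⁴ M min⁻¹, with about 0.0347 M target present. Assume steady formation and read the gap as loss of target. Treat that loss as pseudo-first-order in target, since partner in the beta run stays far above target. The beta loss constant is then 0.0230 min⁻¹, and dividing by the partner charge gives the reading 0.0320 M⁻¹ min⁻¹: κ, the share of target lost per minute per molar of partner. Target's lifetime is τ = 1/(κ[partner]), and with formation rate r, target levels off near rτ.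

Now turn the question round: what must be true for the delta run to match the beta run's 0.0395 M at 68 min? The reading κ puts the delta run's lifetime at 18.4 min, so formation would need 0.00215 M min⁻¹, about twice the beta rate. Yet raising partner from 0.240 M to 0.720 M moved the early rate from 9.21 × 10⁻⁴ M min⁻¹ to 0.00110 M min⁻¹, a factor of 1.20. So keep the beta rate: 68 min spans 3.70 lifetimes, and my reckoning gives 16.5 % of the charge.

The forecast gives 0.3 in partner, 0.5 in starting material and 18 %, reasoning that “Something is dying, and faster with more partner”. It blames a dying catalyst where I read lost target, and its yield stands above mine.

    starting material ⇌ intermediate + by-product (0.06840 min⁻¹, 0.3120 M⁻¹ min⁻¹)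
    intermediate + partner → target (0.8640 M⁻¹ min⁻¹)
    2 starting material ⇌ idle substrate dimer, settled at all times (127.0 M⁻¹)
    target + partner → side product (0.02700 M⁻¹ min⁻¹)

The delta run gives 17.3 %, above my reckoning and below the forecast. The orders are 0.34 in partner and 0.38 in starting material, the second lower than the forecast's. Now use κ on the theta run: this reading from the beta run gives an estimated target lifetime of 130 min in the theta run, longer than the 32.4 min the theta run took to bring target to a quarter of its charge, whereas the estimate of 18.4 min for the delta run is shorter than that theta time.

The readings were computed for substances that don't exist.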